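Remark on the chemistry: ring positions of every intermediate are cited in the numbering of the target ring (C1 ketone, C2 amido carbon, C3 vinylic CH, C4 tertiary carbinol, C5 secondary carbinol, C6 methylene), whatever the systematic name. Assumption: the hydroxycyclopentenone amide is handled as the enol tautomer, and compounds 18, 23 and 32 are taken as purchasable.

## Analysis of the target

The target 37 is a cyclohexenone (C1 ketone, C2 enamide carbon, C3 vinylic CH, C4 tertiary carbinol, C5 secondary carbinol, C6 methylene) with two polyene amide arms. One arm is a (2E,4E,6R)-4,6-dimethyldeca-2,4-dienoyl group on the C2 nitrogen; the other, on C4, is an all-E hepta-1,3,5-trienyl chain ending in an amide of 2-amino-3-hydroxycyclopent-2-enone. There are three stereocentres: C4 (S) and C5 (R) on the ring, whose hydroxyls are cis, and the remote C6 (R) of the dienoyl chain, which has no stereochemical contact with the ring. The C5 hydroxyl is β to the C1 ketone, so base can cause E1cB loss of the C5 oxygen or retro-aldol cleavage; a 4-hydroxycyclohexadienone lies one elimination away. The C4 carbinol is tertiary and flanked by the enamide alkene and the triene, so strong acid invites ionisation; the polyenes are light- and acid-sensitive, and the cyclopentenone amide is a vinylogous acid. The difficulty is the oxygenated quaternary centre C4, in a fixed relation to C5, next to a 2-amidoenone in a ring where every carbon is functionalised differently. The strategy rests on one feature: in a cyclohex-2-enol with the carbinol at C5 and the alkene at C3=C4, the C5 hydroxyl is allylic and can carry an oxidant to its own face, so one catalytically set centre fixes C4 as the cis-diol. An alkyne on C4 serves as a compact, oxidation-proof stand-in for the first (E)-alkene of the triene.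

## Retrosynthetic reasoning

**Triene bond C2'–C3' of the lower chain (37 ⇒ 28 + 36).** The cut is made between the vinyl group on C4 and the dienamide, by a Stille coupling of vinylstannane 28 with bromodienamide 36. This puts the most fragile parts (triene, vinylogous acid, free β-hydroxy ketone) into the last, neutral step, and both alkene geometries are carried in stereospecifically.

**Bromodienamide 36 ⇒ 34 + 31.** The amide bond is cut. Acid 34 comes from bromodienal 33, itself a vinylogous substitution product of the dienolate salt 32. Aminoenol salt 31 comes from dione 29 through oxime 30. All of this is short, achiral chemistry off the main line.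

**Vinylstannane 28 ⇒ 27 ⇒ 26 ⇒ 25.** The (E)-vinyl–tin unit is traced to the terminal alkyne 27 by hydrostannation. The diol protection (26) and the alkyne silyl cap (25) are removed before tin is introduced, because a vinylstannane would not survive the acid needed for the acetal.

**C2–N bond (25 ⇒ 11 + 24).** A copper-catalysed amidation of the α-iodoenone 11 with primary dienamide 24 brings in the whole upper chain at once. It avoids acylating a poorly nucleophilic 2-aminoenone and needs only an enone as the handle.

**Upper chain (24 ⇒ 22 + 23; 22 ⇒ 21 ⇒ 20 ⇒ 19 + 18; 19 ⇒ 17 ⇒ 16 ⇒ 14 ⇒ 12 + 13).** The two alkenes are cut by olefinations that each give the E isomer. The single stereocentre is traced to an auxiliary-controlled methylation of an N-hexanoyl imide, the auxiliary being recovered.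

**C2 iodide and C1 ketone (11 ⇒ 10 ⇒ 9).** Iodination at the α-carbon of enone 10 marks C2. The ketone of 10 is traced to C–H oxidation of cyclohexene 9, in which C1 is the only allylic methylene because the other allylic position, C4, is quaternary.

**Alkene C2=C3 (9 ⇒ 8 ⇒ 6 ⇒ 5).** The acetal is cut back to diol 8. The alkene of 8 comes from a selenoxide elimination of hydroxy selenide 6, which can only go towards C2 because C4 has no hydrogen. Selenide 6 comes from opening epoxide 5 at its secondary carbon C3. The epoxide thus serves twice: its tertiary C–O bond becomes the C4 hydroxyl and its secondary carbon becomes the alkene.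

**C4–O and C3–O bonds (5 ⇒ 4).** The oxirane is cut back to allylic alcohol 4. The forward reaction must deliver oxygen to the alkene face cis to the C5 hydroxyl; a metal bound to that hydroxyl does this, and it is the reason the carbinol is made first.

**Carbinol C5 and the alkynyl group (4 ⇒ 3 ⇒ 1 + 2).** The carbinol comes from enantioselective reduction of ynenone 3, and 3 from Sonogashira coupling of iodoenone 1 with silylacetylene 2. The precursor of the key step is reached in two steps.

## Alternatives that were turned down

**Alternative 1:** Both diol C–O bonds are traced to a dearomatising cis-dihydroxylation of benzoic acid A1 at its ipso and ortho carbons, the carboxyl carbon becoming the first carbon of the lower chain. In the forward step a dioxygenase-expressing, dehydrogenase-deficient whole-cell system turns A1 into (1S,2R)-1,2-dihydroxycyclohexa-3,5-diene-1-carboxylic acid A2.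
- For: one operation on a bulk aromatic sets C4 and C5 with the right relative and absolute configuration, with the carbon substituent already on the quaternary centre. On stereocentres per step it is stronger than the chosen route, which needs steps 2 and 3 for the same result.
- Against: A2 is a 1,3-diene (C2=C3 and C6=C1) that re-aromatises by dehydration. The ring still needs oxygen at C1, nitrogen at C2 and saturation at C6 while C2=C3 is kept. C1 and C2 are the inner carbons of the diene, where cycloadditions do not deliver heteroatoms, so two similar alkenes must be told apart by several redox steps. The carboxyl group must also be reduced at a hindered centre and homologated, and the step needs fermentation with an engineered strain.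
- Comparison: the chosen route spends more steps on the stereocentres but reaches 9 with one alkene and one allylic methylene, so the C1 oxidation and C2 amination have one site each to react at.

**Alternative 2:** The C2–N and C5–O bonds are cut together by a hetero-Diels–Alder reaction. The acylnitroso species, made in situ by periodate oxidation of (2E,4E,6R)-N-hydroxy-4,6-dimethyldeca-2,4-dienamide A3, adds across the termini of silyl dienol ether A4 to give the bicyclic oxazine A5.
- For: the whole upper chain arrives with the nitrogen, the 1,4-relation of N and O matches the diene termini, the electrophilic nitrogen should bond to the enol ether terminus, and the C1 oxygen is already present. On convergence and on how nitrogen is introduced it is stronger than the chosen route, which needs a copper amidation on a base-sensitive enone.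
- Against: C5 is set under the control of the existing quaternary C4, whose alkoxy and alkenyl groups are of similar size, and the dienophile must approach syn to the oxygen. A4 must first be made as a single enantiomer by a separate asymmetric construction, and it can aromatise by losing the C4 alkoxy group. The acylnitroso group can also undergo ene reactions with trisubstituted alkenes. After the cycloaddition C3 is a saturated methylene, so C2=C3 needs a later dehydrogenation; the N–O bond must be reduced beside a dienamide; and the lower chain must still be grown from the allylic silyl ether.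
- Comparison: the chosen route sets both ring centres through a reagent-controlled reduction and a covalently templated oxygen transfer, both with well-understood transition states, and C2=C3 comes directly from the selenoxide elimination.

**Alternative 3:** The C5–O bond is cut by an intramolecular conjugate addition from oxygen tethered at C4. In the forward step the achiral quinol 4-hydroxy-4-[(trimethylsilyl)ethynyl]cyclohexa-2,5-dien-1-one A6 is esterified with an arylboronic acid, and a chiral amine–thiourea catalyst directs the boronate oxygen onto one of the two enantiotopic enone arms, giving the cis-fused boronate A7.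
- For: A7 already has the C1 ketone, the C2=C3 enone, the C6 methylene, the alkynyl carbinol at C4 and the cis oxygen at C5. It is the functional counterpart of enone 10, reached in a fraction of the seven steps the chosen route needs, with no C–H oxidation and no selenium. On step economy it is clearly stronger.
- Against: the absolute configuration depends wholly on a catalyst telling apart two enone arms that differ only in their relation to a small hydroxyl and a slim alkynyl group. The adduct is a β-boryloxy ketone that can revert by retro-oxa-Michael reaction to achiral A6, so enantiopurity can leak during the reaction, boronate exchange or later steps. The boronate must also be exchanged for a group that survives iodination and amidation.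
- Comparison: the chosen route pays several extra steps. In return the configuration is fixed on a robust carbinol by a reduction with clear large/small differentiation, it is relayed irreversibly to C4, and no reversible bond formation can erode it before the ketone exists. From enone 10 onward both routes share the β-alkoxy ketone sensitivity.

Key step: step 3

## Route

Step 1
Reactants: 1 2-iodocyclohex-2-en-1-one; 2 ethynyltriisopropylsilane
Product: 3 2-[(triisopropylsilyl)ethynyl]cyclohex-2-en-1-one
Conditions: Pd(PPh3)2Cl2 (3 mol%), CuI (6 mol%), iPr2NH, THF, 0 °C → rt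
Reagents that add atoms: none
Why: Sonogashira coupling; α-iodoenones add oxidatively to zerovalent palladium very readily and the copper acetylide transmetallates at low temperature, so the enone is not heated with amine.

Step 2
Reactants: 3 2-[(triisopropylsilyl)ethynyl]cyclohex-2-en-1-one
Product: 4 (R)-2-[(triisopropylsilyl)ethynyl]cyclohex-2-en-1-ol
Conditions: (S)-1-methyl-3,3-diphenyltetrahydro-1H,3H-pyrrolo[1,2-c][1,3,2]oxazaborole (15 mol%), BH3·SMe2, THF, −30 °C; MeOH quench
Reagents that add atoms: none
Why: Corey–Bakshi–Shibata reduction; the in-plane alkynyl group blocks the carbonyl lone pair on its side, so the alkenyl flank is the large group and the methylene the small one, and the (S)-oxazaborolidine should deliver hydride to the face that gives the (R)-carbinol (C5 of the target); 1,2-reduction is expected to outpace hydroboration of the hindered silylalkyne.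

Step 3
Reactants: 4 (R)-2-[(triisopropylsilyl)ethynyl]cyclohex-2-en-1-ol
Product: 5 (1R,2R,6S)-1-[(triisopropylsilyl)ethynyl]-7-oxabicyclo[4.1.0]heptan-2-ol (epoxide oxygen cis to the hydroxyl)
Conditions: VO(acac)2 (3 mol%), t-BuOOH (anhydrous, in decane, 1.5 equiv), CH2Cl2, 0 °C → rt
Reagents that add atoms: tert-butyl hydroperoxide, CC(C)(C)OO
Why: The precatalyst is oxidised by the hydroperoxide to pentavalent vanadium, which takes up the C5 alkoxide and an η2-bound tert-butylperoxide, and the C3=C4 π bond then attacks the activated peroxide oxygen from within this complex. The closest known reaction type is the hydroxyl-directed vanadium/alkyl hydroperoxide epoxidation of cyclohex-2-enols, which is syn-selective. The oxirane closes by a concerted [2+1] oxygen-atom transfer through a spiro transition state, so the C4–O and C3–O bonds form on one face in a single event. The new quaternary centre C4 and the new centre C3 are both controlled by the (R)-C5 carbinol through the covalent metal tether, which can only reach the alkene face cis to the hydroxyl; the absolute configuration is inherited from step 2. The step needs face selectivity and chemoselectivity: the enyne alkene is the only olefin, the silyl-capped alkyne is too electron-poor and hindered to be oxidised, and the carbinol sits directly beside the substituted alkene carbon, the geometry this template serves best. Oxidation of the carbinol back to 3 is the competing path and is held down by low temperature and anhydrous peroxide.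

Step 4
Reactants: 5 (1R,2R,6S)-1-[(triisopropylsilyl)ethynyl]-7-oxabicyclo[4.1.0]heptan-2-ol
Product: 6 (1R,2R,3R)-3-(phenylselanyl)-2-[(triisopropylsilyl)ethynyl]cyclohexane-1,2-diol
Conditions: (PhSe)2, NaBH4, EtOH, 0 °C → 60 °C
Reagents that add atoms: diphenyl diselenide, c1ccc(cc1)[Se][Se]c1ccccc1
Why: SN2 epoxide opening by the soft selenolate at the secondary carbon C3 with inversion, trans-diaxial by the Fürst–Plattner rule; the tertiary C4 is closed to backside attack, the silyl cap blocks SN2' attack on the alkyne, and the cis hydroxyl cannot undergo Payne rearrangement, so the C4–O bond and its configuration are kept.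

Step 5
Reactants: 6 (1R,2R,3R)-3-(phenylselanyl)-2-[(triisopropylsilyl)ethynyl]cyclohexane-1,2-diol
Product: 8 (1R,2R)-2-[(triisopropylsilyl)ethynyl]cyclohex-3-ene-1,2-diol, via selenoxide 7 (not isolated)
Conditions: 30% aq H2O2, pyridine, CH2Cl2, 0 °C → rt
Reagents that add atoms: none
Why: Selenide oxidation followed by selenoxide syn-elimination; C4 has no hydrogen, so the only syn β-hydrogen is on C2 and the alkene can form only as C2=C3, while excess peroxide and pyridine remove the selenenic acid before it can add back.

Step 6
Reactants: 8 (1R,2R)-2-[(triisopropylsilyl)ethynyl]cyclohex-3-ene-1,2-diol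
Product: 9 (3aR,7aR)-2,2-dimethyl-3a-[(triisopropylsilyl)ethynyl]-3a,6,7,7a-tetrahydro-1,3-benzodioxole
Conditions: Me2C(OMe)2, PPTS (cat.), CH2Cl2, rt
Reagents that add atoms: 2,2-dimethoxypropane, COC(C)(C)OC
Why: Acid-catalysed transacetalisation; the cis-diol closes a five-membered acetonide readily, and masking the tertiary allylic hydroxyl prevents oxidative 1,3-transposition (Babler–Dauben type) in the next step.

Step 7
Reactants: 9 (3aR,7aR)-2,2-dimethyl-3a-[(triisopropylsilyl)ethynyl]-3a,6,7,7a-tetrahydro-1,3-benzodioxole
Product: 10 (3aR,7aR)-2,2-dimethyl-3a-[(triisopropylsilyl)ethynyl]-3a,7a-dihydro-1,3-benzodioxol-6(7H)-one (C1 ketone, C2=C3 enone)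
Conditions: CrO3, 3,5-dimethylpyrazole, CH2Cl2, −20 °C
Reagents that add atoms: chromium trioxide, O=[Cr](=O)=O
Why: Allylic C–H oxidation of a cyclohexene to the enone with the hexavalent chromium–pyrazole complex; C1 is the only allylic methylene because C4 is quaternary, and the acetonide and silylalkyne are inert to this reagent at low temperature.

Step 8
Reactants: 10 (3aR,7aR)-2,2-dimethyl-3a-[(triisopropylsilyl)ethynyl]-3a,7a-dihydro-1,3-benzodioxol-6(7H)-one
Product: 11 (3aR,7aR)-5-iodo-2,2-dimethyl-3a-[(triisopropylsilyl)ethynyl]-3a,7a-dihydro-1,3-benzodioxol-6(7H)-one (iodine on C2)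
Conditions: I2, pyridine/CH2Cl2 (1:1), 0 °C → rt
Reagents that add atoms: iodine, II
Why: α-Iodination of an enone by the addition–iodination–elimination sequence with pyridine as nucleophilic catalyst (Baylis–Hillman-type mechanism); pyridine is too weak a base to eliminate the C5 oxygen.

Step 9
Reactants: 12 (R)-4-benzyl-2-oxazolidinone; 13 hexanoyl chloride
Product: 14 (R)-4-benzyl-3-hexanoyloxazolidin-2-one
Conditions: Et3N, DMAP (cat.), CH2Cl2, 0 °C → rt
Reagents that add atoms: none
Why: N-acylation of the oxazolidinone with an acid chloride under nucleophilic catalysis; the stereocentre of the auxiliary is untouched.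

Step 10
Reactants: 14 (R)-4-benzyl-3-hexanoyloxazolidin-2-one
Product: 16 (R)-4-benzyl-3-[(R)-2-methylhexanoyl]oxazolidin-2-one, via sodium enolate 15 (not isolated)
Conditions: NaN(SiMe3)2, THF, −78 °C; then MeI, −78 °C
Reagents that add atoms: iodomethane, CI
Why: Evans asymmetric alkylation; the chelated (Z)-enolate is methylated on the face away from the benzyl group, which with the (R)-auxiliary and the butyl chain on the enolate gives the (R)-2-methylhexanoyl centre.

Step 11
Reactants: 16 (R)-4-benzyl-3-[(R)-2-methylhexanoyl]oxazolidin-2-one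
Product: 17 (R)-2-methylhexan-1-ol
Conditions: LiBH4, MeOH (1 equiv), Et2O, 0 °C
Reagents that add atoms: none
Why: Reductive cleavage of the N-acyl oxazolidinone by borohydride at the exocyclic carbonyl; no enolisation takes place, so the α-centre is kept and the auxiliary is recovered.

Step 12
Reactants: 17 (R)-2-methylhexan-1-ol; 18 ethyl 2-(triphenylphosphoranylidene)propanoate
Product: 20 ethyl (2E,4R)-2,4-dimethyloct-2-enoate, via aldehyde 19 (not isolated)
Conditions: (COCl)2, DMSO, CH2Cl2, −78 °C; iPr2NEt; then 18, −78 °C → rt
Reagents that add atoms: none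
Why: Swern oxidation telescoped into a Wittig olefination; the volatile, epimerisable α-branched aldehyde is trapped in the flask, and the stabilised ylide gives the (E)-trisubstituted ester by reversible betaine formation.

Step 13
Reactants: 20 ethyl (2E,4R)-2,4-dimethyloct-2-enoate
Product: 21 (2E,4R)-2,4-dimethyloct-2-en-1-ol
Conditions: iBu2AlH, CH2Cl2, −78 °C; aq potassium sodium tartrate
Reagents that add atoms: none
Why: 1,2-Reduction of an enoate to the allylic alcohol by the aluminium hydride; no conjugate reduction is expected at low temperature.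

Step 14
Reactants: 21 (2E,4R)-2,4-dimethyloct-2-en-1-ol
Product: 22 (2E,4R)-2,4-dimethyloct-2-enal
Conditions: MnO2 (excess), CH2Cl2, rt
Reagents that add atoms: none
Why: Selective allylic alcohol oxidation on the MnO2 surface; the alkene geometry and the γ-stereocentre are not affected.

Step 15
Reactants: 22 (2E,4R)-2,4-dimethyloct-2-enal; 23 diethyl (2-amino-2-oxoethyl)phosphonate
Product: 24 (2E,4E,6R)-4,6-dimethyldeca-2,4-dienamide
Conditions: KOtBu, THF, 0 °C → rt
Reagents that add atoms: none
Why: Horner–Wadsworth–Emmons olefination with a carbamoyl-stabilised phosphonate, which is E-selective and delivers the primary dienamide directly, saving an ester hydrolysis and amidation.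

Step 16
Reactants: 11 (3aR,7aR)-5-iodo-2,2-dimethyl-3a-[(triisopropylsilyl)ethynyl]-3a,7a-dihydro-1,3-benzodioxol-6(7H)-one; 24 (2E,4E,6R)-4,6-dimethyldeca-2,4-dienamide
Product: 25 (2E,4E,6R)-N-[(3aR,7aR)-2,2-dimethyl-6-oxo-3a-[(triisopropylsilyl)ethynyl]-3a,6,7,7a-tetrahydro-1,3-benzodioxol-5-yl]-4,6-dimethyldeca-2,4-dienamide
Conditions: CuI (15 mol%), MeNHCH2CH2NHMe (30 mol%), K2CO3, toluene, 60 °C
Reagents that add atoms: none
Why: Goldberg-type copper/diamine-catalysed N-vinylation of a primary amide with a vinyl iodide; the α-iodoenone is an activated partner, the C–I bond is replaced with retention of the alkene position, and the silyl cap keeps the alkyne away from copper acetylide chemistry.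

Step 17
Reactants: 25 (2E,4E,6R)-N-[(3aR,7aR)-2,2-dimethyl-6-oxo-3a-[(triisopropylsilyl)ethynyl]-3a,6,7,7a-tetrahydro-1,3-benzodioxol-5-yl]-4,6-dimethyldeca-2,4-dienamide
Product: 26 (2E,4E,6R)-N-[(3aR,7aR)-3a-ethynyl-2,2-dimethyl-6-oxo-3a,6,7,7a-tetrahydro-1,3-benzodioxol-5-yl]-4,6-dimethyldeca-2,4-dienamide
Conditions: Bu4NF, AcOH (1:1), THF, 0 °C → rt
Reagents that add atoms: none
Why: Fluoride-induced protodesilylation of the alkynylsilane; acetic acid buffers the basicity of fluoride so that the C6 enolate is not formed, and the acetonide blocks retro-aldol cleavage.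

Step 18
Reactants: 26 (2E,4E,6R)-N-[(3aR,7aR)-3a-ethynyl-2,2-dimethyl-6-oxo-3a,6,7,7a-tetrahydro-1,3-benzodioxol-5-yl]-4,6-dimethyldeca-2,4-dienamide
Product: 27 (2E,4E,6R)-N-[(3R,4R)-3-ethynyl-3,4-dihydroxy-6-oxocyclohex-1-en-1-yl]-4,6-dimethyldeca-2,4-dienamide (same spatial arrangement as the target; the C4 descriptor differs only through substituent priorities)
Conditions: AcOH/H2O (4:1), 40 °C
Reagents that add atoms: none
Why: Acid-catalysed acetal hydrolysis through the isopropylidene oxocarbenium ion; it is done before the triene is attached, while C4 is only propargylic and next to an electron-poor enone and is therefore hard to ionise.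

Step 19
Reactants: 27 (2E,4E,6R)-N-[(3R,4R)-3-ethynyl-3,4-dihydroxy-6-oxocyclohex-1-en-1-yl]-4,6-dimethyldeca-2,4-dienamide
Product: 28 (2E,4E,6R)-N-[(3R,4R)-3,4-dihydroxy-6-oxo-3-[(E)-2-(tributylstannyl)ethenyl]cyclohex-1-en-1-yl]-4,6-dimethyldeca-2,4-dienamide
Conditions: Bu3SnH (slow addition), Pd(PPh3)2Cl2 (3 mol%), THF, 0 °C
Reagents that add atoms: tributyltin hydride, CCCC[SnH](CCCC)CCCC
Why: Palladium-catalysed syn-hydrostannation of a terminal alkyne; the quaternary propargylic carbon steers tin to the terminal carbon, giving the (E)-vinylstannane, and the enone is electron-rich at C3 (enamide) and hindered, so conjugate reduction should be slow.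

Step 20
Reactants: 29 cyclopentane-1,3-dione
Product: 30 2-(hydroxyimino)cyclopentane-1,3-dione
Conditions: NaNO2, aq HCl, 0 °C
Reagents that add atoms: sodium nitrite, [Na+].[O-]N=O
Why: Nitrosation of the activated methylene of a 1,3-dione, followed by tautomerisation to the oxime.

Step 21
Reactants: 30 2-(hydroxyimino)cyclopentane-1,3-dione
Product: 31 2-amino-3-hydroxycyclopent-2-en-1-one hydrochloride
Conditions: H2 (1 atm), 10% Pd/C, HCl, MeOH, rt
Reagents that add atoms: hydrogen chloride, Cl
Why: Catalytic hydrogenolysis of the oxime N–O bond and reduction to the amine, trapped as the hydrochloride so that the aminoenol does not condense with itself.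

Step 22
Reactants: 32 potassium (1E,3E)-5-oxopenta-1,3-dien-1-olate (glutaconaldehyde potassium salt)
Product: 33 (2E,4E)-5-bromopenta-2,4-dienal
Conditions: PPh3, Br2, CH2Cl2, 0 °C; then 32, 0 °C → rt; I2 (trace) to equilibrate
Reagents that add atoms: bromine, BrBr
Why: Vinylogous deoxybromination: the dienolate oxygen is activated on phosphorus and replaced by bromide through addition–elimination, and the conjugated product settles to the 2E,4E isomer.

Step 23
Reactants: 33 (2E,4E)-5-bromopenta-2,4-dienal
Product: 34 (2E,4E)-5-bromopenta-2,4-dienoic acid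
Conditions: NaClO2, NaH2PO4, 2-methylbut-2-ene, t-BuOH/H2O, 0 °C → rt
Reagents that add atoms: sodium chlorite, [Na+].[O-]Cl=O
Why: Pinnick oxidation; chlorous acid oxidises the aldehyde only, and the scavenger alkene removes hypochlorous acid before it can attack the diene.

Step 24
Reactants: 34 (2E,4E)-5-bromopenta-2,4-dienoic acid; 31 2-amino-3-hydroxycyclopent-2-en-1-one hydrochloride
Product: 36 (2E,4E)-5-bromo-N-(2-hydroxy-5-oxocyclopent-1-en-1-yl)penta-2,4-dienamide, via acid chloride 35 (not isolated)
Conditions: (COCl)2, DMF (cat.), CH2Cl2, 0 °C → rt; concentrate; then 31, pyridine, THF, 0 °C → rt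
Reagents that add atoms: none
Why: Acid chloride formation and N-acylation of the aminoenol; the amine is the more nucleophilic site, and any enol ester formed should transfer its acyl group to nitrogen.

Step 25
Reactants: 28 (2E,4E,6R)-N-[(3R,4R)-3,4-dihydroxy-6-oxo-3-[(E)-2-(tributylstannyl)ethenyl]cyclohex-1-en-1-yl]-4,6-dimethyldeca-2,4-dienamide; 36 (2E,4E)-5-bromo-N-(2-hydroxy-5-oxocyclopent-1-en-1-yl)penta-2,4-dienamide
Product: 37 (2E,4E,6R)-N-[(3S,4R)-3,4-dihydroxy-3-[(1E,3E,5E)-7-[(2-hydroxy-5-oxocyclopent-1-en-1-yl)amino]-7-oxohepta-1,3,5-trien-1-yl]-6-oxocyclohex-1-en-1-yl]-4,6-dimethyldeca-2,4-dienamide (target)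
Conditions: Pd(MeCN)2Cl2 (8 mol%), DMF, rt, dark
Reagents that add atoms: none
Why: Stille coupling of a vinylstannane with a dienyl bromide under ligand-free, base-free conditions; both alkene geometries are transferred with retention, and the free diol, the β-hydroxy ketone and the vinylogous acid all tolerate the neutral medium.

## Compound list

1 | 2-iodocyclohex-2-en-1-one | O=C1CCCC=C1I | starting material
2 | ethynyltriisopropylsilane | C#C[Si](C(C)C)(C(C)C)C(C)C | starting material
3 | 2-[(triisopropylsilyl)ethynyl]cyclohex-2-en-1-one | CC(C)[Si](C(C)C)(C(C)C)C#CC1=CCCCC1=O | intermediate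
4 | (R)-2-[(triisopropylsilyl)ethynyl]cyclohex-2-en-1-ol | CC(C)[Si](C(C)C)(C(C)C)C#CC1=CCCC[C@H]1O | intermediate
5 | (1R,2R,6S)-1-[(triisopropylsilyl)ethynyl]-7-oxabicyclo[4.1.0]heptan-2-ol | CC(C)[Si](C(C)C)(C(C)C)C#C[C@]12O[C@H]1CCC[C@H]2O | intermediate
6 | (1R,2R,3R)-3-(phenylselanyl)-2-[(triisopropylsilyl)ethynyl]cyclohexane-1,2-diol | O[C@@H]1CCC[C@@H]([Se]c2ccccc2)[C@@]1(O)C#C[Si](C(C)C)(C(C)C)C(C)C | intermediate
7 | (1R,2R,3R)-3-(phenylseleninyl)-2-[(triisopropylsilyl)ethynyl]cyclohexane-1,2-diol (selenoxide, mixed at selenium) | O[C@@H]1CCC[C@@H]([Se](=O)c2ccccc2)[C@@]1(O)C#C[Si](C(C)C)(C(C)C)C(C)C | intermediate (not isolated)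
8 | (1R,2R)-2-[(triisopropylsilyl)ethynyl]cyclohex-3-ene-1,2-diol | O[C@@H]1CCC=C[C@@]1(O)C#C[Si](C(C)C)(C(C)C)C(C)C | intermediate
9 | (3aR,7aR)-2,2-dimethyl-3a-[(triisopropylsilyl)ethynyl]-3a,6,7,7a-tetrahydro-1,3-benzodioxole | CC1(C)O[C@@H]2CCC=C[C@@]2(O1)C#C[Si](C(C)C)(C(C)C)C(C)C | intermediate
10 | (3aR,7aR)-2,2-dimethyl-3a-[(triisopropylsilyl)ethynyl]-3a,7a-dihydro-1,3-benzodioxol-6(7H)-one | CC1(C)O[C@@H]2CC(=O)C=C[C@@]2(O1)C#C[Si](C(C)C)(C(C)C)C(C)C | intermediate
11 | (3aR,7aR)-5-iodo-2,2-dimethyl-3a-[(triisopropylsilyl)ethynyl]-3a,7a-dihydro-1,3-benzodioxol-6(7H)-one | CC1(C)O[C@@H]2CC(=O)C(I)=C[C@@]2(O1)C#C[Si](C(C)C)(C(C)C)C(C)C | intermediate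
12 | (R)-4-benzyl-2-oxazolidinone | O=C1N[C@H](Cc2ccccc2)CO1 | starting material
13 | hexanoyl chloride | CCCCCC(Cl)=O | starting material
14 | (R)-4-benzyl-3-hexanoyloxazolidin-2-one | CCCCCC(=O)N1[C@H](Cc2ccccc2)COC1=O | intermediate
15 | sodium (Z)-enolate of 14 | CCCC/C=C(\[O-])N1[C@H](Cc2ccccc2)COC1=O.[Na+] | intermediate (not isolated)
16 | (R)-4-benzyl-3-[(R)-2-methylhexanoyl]oxazolidin-2-one | CCCC[C@@H](C)C(=O)N1[C@H](Cc2ccccc2)COC1=O | intermediate
17 | (R)-2-methylhexan-1-ol | CCCC[C@@H](C)CO | intermediate
18 | ethyl 2-(triphenylphosphoranylidene)propanoate | CCOC(=O)C(C)=P(c1ccccc1)(c1ccccc1)c1ccccc1 | starting material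
19 | (R)-2-methylhexanal | CCCC[C@@H](C)C=O | intermediate (not isolated)
20 | ethyl (2E,4R)-2,4-dimethyloct-2-enoate | CCCC[C@@H](C)/C=C(\C)C(=O)OCC | intermediate
21 | (2E,4R)-2,4-dimethyloct-2-en-1-ol | CCCC[C@@H](C)/C=C(\C)CO | intermediate
22 | (2E,4R)-2,4-dimethyloct-2-enal | CCCC[C@@H](C)/C=C(\C)C=O | intermediate
23 | diethyl (2-amino-2-oxoethyl)phosphonate | CCOP(=O)(CC(N)=O)OCC | starting material
24 | (2E,4E,6R)-4,6-dimethyldeca-2,4-dienamide | CCCC[C@@H](C)/C=C(C)/C=C/C(N)=O | intermediate
25 | (2E,4E,6R)-N-[(3aR,7aR)-2,2-dimethyl-6-oxo-3a-[(triisopropylsilyl)ethynyl]-3a,6,7,7a-tetrahydro-1,3-benzodioxol-5-yl]-4,6-dimethyldeca-2,4-dienamide | CCCC[C@@H](C)/C=C(C)/C=C/C(=O)NC1=C[C@]2(C#C[Si](C(C)C)(C(C)C)C(C)C)OC(C)(C)O[C@@H]2CC1=O | intermediate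
26 | (2E,4E,6R)-N-[(3aR,7aR)-3a-ethynyl-2,2-dimethyl-6-oxo-3a,6,7,7a-tetrahydro-1,3-benzodioxol-5-yl]-4,6-dimethyldeca-2,4-dienamide | CCCC[C@@H](C)/C=C(C)/C=C/C(=O)NC1=C[C@]2(C#C)OC(C)(C)O[C@@H]2CC1=O | intermediate
27 | (2E,4E,6R)-N-[(3R,4R)-3-ethynyl-3,4-dihydroxy-6-oxocyclohex-1-en-1-yl]-4,6-dimethyldeca-2,4-dienamide | CCCC[C@@H](C)/C=C(C)/C=C/C(=O)NC1=C[C@@](O)(C#C)[C@H](O)CC1=O | intermediate
28 | (2E,4E,6R)-N-[(3R,4R)-3,4-dihydroxy-6-oxo-3-[(E)-2-(tributylstannyl)ethenyl]cyclohex-1-en-1-yl]-4,6-dimethyldeca-2,4-dienamide | CCCC[C@@H](C)/C=C(C)/C=C/C(=O)NC1=C[C@@](O)(/C=C/[Sn](CCCC)(CCCC)CCCC)[C@H](O)CC1=O | intermediate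
29 | cyclopentane-1,3-dione | O=C1CCC(=O)C1 | starting material
30 | 2-(hydroxyimino)cyclopentane-1,3-dione | O=C1CCC(=O)C1=NO | intermediate
31 | 2-amino-3-hydroxycyclopent-2-en-1-one hydrochloride | Cl.NC1=C(O)CCC1=O | intermediate
32 | potassium (1E,3E)-5-oxopenta-1,3-dien-1-olate | [K+].[O-]/C=C/C=C/C=O | starting material
33 | (2E,4E)-5-bromopenta-2,4-dienal | Br/C=C/C=C/C=O | intermediate
34 | (2E,4E)-5-bromopenta-2,4-dienoic acid | OC(=O)/C=C/C=C/Br | intermediate
35 | (2E,4E)-5-bromopenta-2,4-dienoyl chloride | ClC(=O)/C=C/C=C/Br | intermediate (not isolated)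
36 | (2E,4E)-5-bromo-N-(2-hydroxy-5-oxocyclopent-1-en-1-yl)penta-2,4-dienamide | Br/C=C/C=C/C(=O)NC1=C(O)CCC1=O | intermediate
37 | (2E,4E,6R)-N-[(3S,4R)-3,4-dihydroxy-3-[(1E,3E,5E)-7-[(2-hydroxy-5-oxocyclopent-1-en-1-yl)amino]-7-oxohepta-1,3,5-trien-1-yl]-6-oxocyclohex-1-en-1-yl]-4,6-dimethyldeca-2,4-dienamide | CCCC[C@@H](C)/C=C(C)/C=C/C(=O)NC1=C[C@@](O)(/C=C/C=C/C=C/C(=O)NC2=C(O)CCC2=O)[C@H](O)CC1=O | target

## Step count and least certain steps

Total step count: 25. Longest linear sequence: 13 steps (steps 1–8, 16–19 and 25). The upper chain (steps 9–15) joins at step 16 and the lower chain (steps 20–24) at step 25.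

**Step 3 (key step).** The most likely failure is oxidation of the allylic carbinol to the ynenone competing with oxygen transfer. The alkynyl group makes the alkene less nucleophilic and exerts little allylic strain to hold the hydroxyl pseudoaxial, so the metal alkoxide may lose hydride faster than it epoxidises; loss of face selectivity is less likely. The fallback sets out from 4 and installs the C4 oxygen through a tethered carbonate instead of an oxidant. Acylation of 4 with di-tert-butyl dicarbonate and DMAP gives tert-butyl (1R)-2-[(triisopropylsilyl)ethynyl]cyclohex-2-en-1-yl carbonate F1. Iodine monobromide in toluene at low temperature closes the carbonate carbonyl oxygen onto C4 in a 5-exo iodocarbonate cyclisation, necessarily cis to the C5 oxygen, with iodine anti at C3, giving (3aR,4R,7aR)-4-iodo-3a-[(triisopropylsilyl)ethynyl]hexahydro-1,3-benzodioxol-2-one F2. E2 elimination with DBU in warm toluene can only go towards C2 and gives (3aR,7aR)-3a-[(triisopropylsilyl)ethynyl]-3a,6,7,7a-tetrahydro-1,3-benzodioxol-2-one F3. Methanolysis with K2CO3 in methanol then gives 8, where the route is rejoined without steps 3–5.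

**Step 7.** Hydrogen abstraction at C1 gives a delocalised allyl intermediate, so oxygenation at C3 with alkene shift (allylic transposition) is possible, as is over-oxidation or attack at the acetonide methine. The fallback sets out from 9 and uses a pericyclic two-stage sequence that cannot transpose. SeO2 (catalytic) with t-BuOOH in CH2Cl2 performs an ene reaction followed by a [2,3]-shift, returning oxygen to C1 and giving (3aR,7aR)-2,2-dimethyl-3a-[(triisopropylsilyl)ethynyl]-3a,6,7,7a-tetrahydro-1,3-benzodioxol-6-ol F4 as a mixture of C1 epimers. Dess–Martin periodinane then oxidises both epimers to 10.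

**Step 16.** Carbonate at 60 °C may deprotonate C6 and expel the C5 acetal oxygen (E1cB), which would erase the C5 stereocentre; reductive loss of iodine is a second risk. The fallback sets out from 11 and removes the ketone for the duration of the coupling. Luche reduction (NaBH4, CeCl3·7H2O, MeOH, −78 °C) gives (3aR,7aR)-5-iodo-2,2-dimethyl-3a-[(triisopropylsilyl)ethynyl]-3a,6,7,7a-tetrahydro-1,3-benzodioxol-6-ol F5 as a C1 epimer mixture. The same CuI/diamine amidation with 24, now on a simple vinyl iodide with no acidic α-hydrogen, gives (2E,4E,6R)-N-[(3aR,7aR)-6-hydroxy-2,2-dimethyl-3a-[(triisopropylsilyl)ethynyl]-3a,6,7,7a-tetrahydro-1,3-benzodioxol-5-yl]-4,6-dimethyldeca-2,4-dienamide F6. Dess–Martin oxidation of the allylic alcohol returns to 25.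

**Step 17.** Fluoride may act as a base and trigger the same elimination of the C5 oxygen, or, if heavily buffered, leave the hindered silyl group in place. The fallback sets out from 25 and brackets the desilylation with a reduction and an oxidation. Luche reduction of 25 gives the allylic alcohol F6 described above (C1 epimer mixture). Unbuffered Bu4NF in THF then removes the silyl group safely, since no ketone is present, giving (2E,4E,6R)-N-[(3aR,7aR)-3a-ethynyl-6-hydroxy-2,2-dimethyl-3a,6,7,7a-tetrahydro-1,3-benzodioxol-5-yl]-4,6-dimethyldeca-2,4-dienamide F7. Dess–Martin oxidation returns to 26.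

**Step 19.** The free tertiary hydroxyl may coordinate and divert tin to the internal alkyne carbon, or palladium hydride may reduce the enone in a conjugate sense. The fallback sets out from 26 and postpones the acetal cleavage to the end. Hydrostannation of 26, whose propargylic oxygen is a hindered acetal, under the same palladium catalysis gives (2E,4E,6R)-N-[(3aR,7aR)-2,2-dimethyl-6-oxo-3a-[(E)-2-(tributylstannyl)ethenyl]-3a,6,7,7a-tetrahydro-1,3-benzodioxol-5-yl]-4,6-dimethyldeca-2,4-dienamide F8. Stille coupling with 36 as in step 25 gives the acetonide of the target, (2E,4E,6R)-N-[(3aS,7aR)-3a-[(1E,3E,5E)-7-[(2-hydroxy-5-oxocyclopent-1-en-1-yl)amino]-7-oxohepta-1,3,5-trien-1-yl]-2,2-dimethyl-6-oxo-3a,6,7,7a-tetrahydro-1,3-benzodioxol-5-yl]-4,6-dimethyldeca-2,4-dienamide F9. Brief hydrolysis in aqueous acetic acid in the dark then gives 37; the price is acid exposure of the finished polyene.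

## Further compounds

F1 | step 3 | tert-butyl (1R)-2-[(triisopropylsilyl)ethynyl]cyclohex-2-en-1-yl carbonate | CC(C)(C)OC(=O)O[C@@H]1CCCC=C1C#C[Si](C(C)C)(C(C)C)C(C)C
F2 | step 3 | (3aR,4R,7aR)-4-iodo-3a-[(triisopropylsilyl)ethynyl]hexahydro-1,3-benzodioxol-2-one | O=C1O[C@@H]2CCC[C@@H](I)[C@@]2(O1)C#C[Si](C(C)C)(C(C)C)C(C)C
F3 | step 3 | (3aR,7aR)-3a-[(triisopropylsilyl)ethynyl]-3a,6,7,7a-tetrahydro-1,3-benzodioxol-2-one | O=C1O[C@@H]2CCC=C[C@@]2(O1)C#C[Si](C(C)C)(C(C)C)C(C)C
F4 | step 7 | (3aR,7aR)-2,2-dimethyl-3a-[(triisopropylsilyl)ethynyl]-3a,6,7,7a-tetrahydro-1,3-benzodioxol-6-ol (C6 epimers) | CC1(C)O[C@@H]2CC(O)C=C[C@@]2(O1)C#C[Si](C(C)C)(C(C)C)C(C)C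
F5 | step 16 | (3aR,7aR)-5-iodo-2,2-dimethyl-3a-[(triisopropylsilyl)ethynyl]-3a,6,7,7a-tetrahydro-1,3-benzodioxol-6-ol (C6 epimers) | CC1(C)O[C@@H]2CC(O)C(I)=C[C@@]2(O1)C#C[Si](C(C)C)(C(C)C)C(C)C
F6 | step 16 | (2E,4E,6R)-N-[(3aR,7aR)-6-hydroxy-2,2-dimethyl-3a-[(triisopropylsilyl)ethynyl]-3a,6,7,7a-tetrahydro-1,3-benzodioxol-5-yl]-4,6-dimethyldeca-2,4-dienamide (C6 epimers) | CCCC[C@@H](C)/C=C(C)/C=C/C(=O)NC1=C[C@]2(C#C[Si](C(C)C)(C(C)C)C(C)C)OC(C)(C)O[C@@H]2CC1O
F7 | step 17 | (2E,4E,6R)-N-[(3aR,7aR)-3a-ethynyl-6-hydroxy-2,2-dimethyl-3a,6,7,7a-tetrahydro-1,3-benzodioxol-5-yl]-4,6-dimethyldeca-2,4-dienamide (C6 epimers) | CCCC[C@@H](C)/C=C(C)/C=C/C(=O)NC1=C[C@]2(C#C)OC(C)(C)O[C@@H]2CC1O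
F8 | step 19 | (2E,4E,6R)-N-[(3aR,7aR)-2,2-dimethyl-6-oxo-3a-[(E)-2-(tributylstannyl)ethenyl]-3a,6,7,7a-tetrahydro-1,3-benzodioxol-5-yl]-4,6-dimethyldeca-2,4-dienamide | CCCC[C@@H](C)/C=C(C)/C=C/C(=O)NC1=C[C@]2(/C=C/[Sn](CCCC)(CCCC)CCCC)OC(C)(C)O[C@@H]2CC1=O
F9 | step 19 | (2E,4E,6R)-N-[(3aS,7aR)-3a-[(1E,3E,5E)-7-[(2-hydroxy-5-oxocyclopent-1-en-1-yl)amino]-7-oxohepta-1,3,5-trien-1-yl]-2,2-dimethyl-6-oxo-3a,6,7,7a-tetrahydro-1,3-benzodioxol-5-yl]-4,6-dimethyldeca-2,4-dienamide | CCCC[C@@H](C)/C=C(C)/C=C/C(=O)NC1=C[C@]2(/C=C/C=C/C=C/C(=O)NC3=C(O)CCC3=O)OC(C)(C)O[C@@H]2CC1=O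
A1 | alternative 1 | benzoic acid | OC(=O)c1ccccc1
A2 | alternative 1 | (1S,2R)-1,2-dihydroxycyclohexa-3,5-diene-1-carboxylic acid | C1=C[C@@](O)(C(=O)O)[C@H](O)C=C1
A3 | alternative 2 | (2E,4E,6R)-N-hydroxy-4,6-dimethyldeca-2,4-dienamide | CCCC[C@@H](C)/C=C(C)/C=C/C(=O)NO
A4 | alternative 2 | (5R)-2-[(tert-butyldimethylsilyl)oxy]-5-(methoxymethoxy)-5-[(E)-3-[(tert-butyldiphenylsilyl)oxy]prop-1-en-1-yl]cyclohexa-1,3-diene | CC(C)(C)[Si](C)(C)OC1=CC[C@@](OCOC)(/C=C/CO[Si](c2ccccc2)(c2ccccc2)C(C)(C)C)C=C1
A5 | alternative 2 | N-dienoyl 2-oxa-3-azabicyclo[2.2.2]octene silyl enol ether | CCCC[C@@H](C)/C=C(C)/C=C/C(=O)N1O[C@@H]2C=C(O[Si](C)(C)C(C)(C)C)[C@H]1C[C@@]2(OCOC)/C=C/CO[Si](c3ccccc3)(c4ccccc4)C(C)(C)C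
A6 | alternative 3 | 4-hydroxy-4-[(trimethylsilyl)ethynyl]cyclohexa-2,5-dien-1-one | C[Si](C)(C)C#CC1(O)C=CC(=O)C=C1
A7 | alternative 3 | cis-fused phenylboronate of 4,5-dihydroxy-4-[(trimethylsilyl)ethynyl]cyclohex-2-en-1-one | O=C1C=C[C@@](O2)(C#C[Si](C)(C)C)[C@H](OB2c3ccccc3)C1
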